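**Retrosynthetic overview**

- Atom labels run along the target chain: C1 = exocyclic CH2; ring A = C2–C3–C4–C5(H)(Br)–C6(Me2)–C7(spiro); ring B = C7–C8–C9–C10(Cl)(Me)–C11(H)(Br)–C12. The strategy rests on the C5 bromide of ring A, which is secondary, neopentylic (next to quaternary C6) and 1,4 to C2.
- C1=C2 comes from a C2 ketone by methylenation. Ring A is closed last, from a bromomethyl ketone on C7, by an atom-transfer radical cyclisation that makes C3–C4 and C5–Br together.
- The bromomethyl ketone comes from an acid chloride (diazo ketone, then HBr). The acid chloride comes from a bromolactone by SOCl2/ZnCl2 (O to Cl at C10 with retention). Bromolactonisation of the (R)-acid sets C10 and C11 from C7.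
- The (R)-acid comes from resolution of the racemic acid made by Ireland–Claisen rearrangement of the prenyl ester of 4-methylcyclohex-3-ene-1-carboxylic acid. Ring B is bought; the C7–C6 bond and the vinyl group (C5=C4) are made in the rearrangement.

Key step: step 7

Remark 1: which enantiomer of 1-phenylethan-1-amine gives the less soluble salt with the (R)-acid in step 3 cannot be predicted; the one that proves to give it is used, and the absolute configuration at C7 would be confirmed by X-ray analysis of the bromolactone of step 4.

Remark 2: the sense of induction of the bis(oxazoline) ligand in step 7 cannot be predicted either; the ligand is used as the enantiomer that favours the target configuration at C5.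

**Route**

Step 1
Reactants: 1 4-methylcyclohex-3-ene-1-carboxylic acid (racemic); 2 3-methylbut-2-en-1-ol (prenol)
Product: 3 3-methylbut-2-en-1-yl 4-methylcyclohex-3-ene-1-carboxylate (racemic)
Conditions: DCC, DMAP (cat.), CH2Cl2, 0 °C to rt
Reagents that add atoms: none
Why: Steglich esterification joins the secondary acid and the primary allylic alcohol under neutral conditions that leave both alkenes alone, and the α-stereocentre of racemic 1 does not matter because step 2 erases it.

Step 2
Reactants: 3 3-methylbut-2-en-1-yl 4-methylcyclohex-3-ene-1-carboxylate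
Product: 6 rac-4-methyl-1-(2-methylbut-3-en-2-yl)cyclohex-3-ene-1-carboxylic acid, via silyl ketene acetal 4 (not isolated), via trimethylsilyl ester 5 (not isolated)
Conditions: LiN(iPr)2, THF, −78 °C; Me3SiCl; −78 to 60 °C; then 1 M HCl
Reagents that add atoms: none
Why: Ireland–Claisen rearrangement, in which the O-silylated ester enolate undergoes a [3,3]-sigmatropic shift that bonds the ring α-carbon (C7) to the dimethyl-bearing allyl terminus (C6) and moves the double bond to the terminal vinyl position (a reaction known to form vicinal quaternary carbons), with C7 formed racemic because the two enolate faces are enantiotopic.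

Step 3
Reactants: 6 rac-4-methyl-1-(2-methylbut-3-en-2-yl)cyclohex-3-ene-1-carboxylic acid; 7 1-phenylethan-1-amine (enantiomer as required to crystallise the salt of the (R)-acid)
Product: 8 1-phenylethylammonium (R)-4-methyl-1-(2-methylbut-3-en-2-yl)cyclohex-3-ene-1-carboxylate
Conditions: EtOAc–heptane, crystallisation, recrystallised to constant rotation
Reagents that add atoms: none
Why: Classical resolution by crystallisation of diastereomeric ammonium carboxylates fixes the absolute configuration of C7, the only stereocentre at this stage.

Step 4
Reactants: 8 1-phenylethylammonium (R)-4-methyl-1-(2-methylbut-3-en-2-yl)cyclohex-3-ene-1-carboxylate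
Product: 10 (1S,4R,6S)-6-bromo-1-methyl-4-(2-methylbut-3-en-2-yl)-2-oxabicyclo[2.2.2]octan-3-one (O on C10 cis to C2; Br on C11 anti to that O), via free (R)-acid 9 (not isolated)
Conditions: 1 M HCl, Et2O (acid set free); then NBS (1.0 equiv), THF, 0 °C, dark
Reagents that add atoms: N-bromosuccinimide, O=C1CCC(=O)N1Br
Why: Bromolactonisation, in which the bromonium ion forms on the electron-rich trisubstituted ring alkene rather than on the hindered vinyl group and is opened at tertiary C10 (Markovnikov, 6-endo, the mode α-terpineol follows in halo-etherification to the 1,8-cineole skeleton) by the axial carboxyl group, which can reach C10 only on its own face, so that oxygen ends cis to C2 and bromine on C11 anti to it and both centres are set from C7.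

Step 5
Reactants: 10 (1S,4R,6S)-6-bromo-1-methyl-4-(2-methylbut-3-en-2-yl)-2-oxabicyclo[2.2.2]octan-3-one
Product: 11 (1R,3S,4S)-3-bromo-4-chloro-4-methyl-1-(2-methylbut-3-en-2-yl)cyclohexane-1-carbonyl chloride
Conditions: SOCl2, ZnCl2 (5 mol%), 1,2-dichloroethane, 50 °C
Reagents that add atoms: thionyl chloride, ClS(Cl)=O
Why: Chlorinative opening of a lactone to the chloro acyl chloride with SOCl2/ZnCl2 (known for butyrolactones and for lactones with a tertiary alkyl oxygen), in which the zinc-bound lactone ionises at tertiary C10 with help from the C11 bromine that lies antiperiplanar to the C10–O bond in the bicycle, and chloride opens the bromonium ion at C10 from the face the oxygen has left, so that C10 keeps its configuration (Cl cis to C2, trans to Br) while the carboxylate is taken out of the equilibrium as the acid chloride.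

Step 6
Reactants: 11 (1R,3S,4S)-3-bromo-4-chloro-4-methyl-1-(2-methylbut-3-en-2-yl)cyclohexane-1-carbonyl chloride; 12 (trimethylsilyl)diazomethane
Product: 14 2-bromo-1-[(1R,3S,4S)-3-bromo-4-chloro-4-methyl-1-(2-methylbut-3-en-2-yl)cyclohexyl]ethan-1-one, via diazo ketone 13 (not isolated)
Conditions: Me3SiCHN2 (3 equiv), MeCN–THF, 0 °C to rt; then 48% aq. HBr, 0 °C
Reagents that add atoms: hydrogen bromide, Br
Why: Arndt–Eistert-type acylation of the diazoalkane at carbon (the silyl group leaves as Me3SiCl, which the aqueous acid hydrolyses) gives the α-diazo ketone, which HBr protonates at carbon to a diazonium ion that bromide displaces with loss of N2, all at 0 °C so that the tertiary chloride, the secondary bromide and the vinyl group are not touched.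

Step 7
Reactants: 14 2-bromo-1-[(1R,3S,4S)-3-bromo-4-chloro-4-methyl-1-(2-methylbut-3-en-2-yl)cyclohexyl]ethan-1-one
Product: 15 (4R,6R,8S,9S)-4,8-dibromo-9-chloro-5,5,9-trimethylspiro[5.5]undecan-1-one
Conditions: CuBr (10 mol%), CuBr2 (10 mol%), 2,2'-isopropylidenebis(4-tert-butyl-2-oxazoline) (22 mol%, the enantiomer that gives 15), degassed 1,2-dichloroethane, 70 °C, slow addition of 14 (about 0.01 M)
Reagents that add atoms: none
Why: Proposed new method: monovalent copper takes bromine only from the activated C3–Br bond of the α-bromo ketone, the electrophilic C3 radical adds to the terminal alkene carbon C4, and the resulting C5 radical takes bromine from the ligated CuBr2 (divalent copper), which returns monovalent copper. The closest known reaction type is the copper-catalysed atom-transfer (Kharasch-type) radical cyclisation of α-halo carbonyl compounds with achiral nitrogen ligands; new here is a C2-symmetric bis(oxazoline) on copper that has to control the face of bromine transfer to a non-stabilised secondary radical, the nearest analogies being the enantioselective trapping of prochiral radicals by bis(oxazoline)-ligated copper in C–C and C–N bond formation and the stereocontrolled halogen rebound of engineered haem enzymes. Ring A closes in the 6-endo-trig mode, because an α-keto radical whose carbonyl group lies inside the forming ring prefers endo closure and the 5-exo path would have to attack C5 next to quaternary C6. C5 is the only new stereocentre: the target needs bromine on the ring A face that carries C12 (an equatorial C–Br bond on the chair with C8 axial), and since the two faces differ in the substrate only through the distant C11–Br the substrate gives no reliable bias, so the choice is handed to the ligand, which meets a radical centre flanked by very different groups (C4H2 and C6Me2). The step needs chemoselectivity (the ring B halides are unactivated and stay), endo regioselectivity (ketone and C6, as above) and face selectivity at C5 (ligand); added CuBr2 and slow addition of 14 keep the bromine transfer on copper and hold back the unselective chain transfer from 14 itself.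

Step 8
Reactants: 15 (4R,6R,8S,9S)-4,8-dibromo-9-chloro-5,5,9-trimethylspiro[5.5]undecan-1-one
Product: 16 (2R,6S,8S,9S)-2,8-dibromo-9-chloro-1,1,9-trimethyl-5-methylidenespiro[5.5]undecane
Conditions: Cp2TiMe2 (3 equiv), toluene, 70 °C, dark
Reagents that add atoms: dimethyltitanocene Cp2TiMe2, C[Ti](C)(C1C=CC=C1)C1C=CC=C1
Why: Petasis methylenation, in which Cp2Ti=CH2 formed by loss of methane adds to the carbonyl group by [2+2] cycloaddition and the oxatitanacyclobutane collapses to the alkene, a non-basic olefination that works on hindered, enolisable ketones, leaves alkyl halides alone and touches no stereocentre.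

**Compound list**

1 | 4-methylcyclohex-3-ene-1-carboxylic acid (racemic) | CC1=CCC(CC1)C(O)=O | starting material
2 | 3-methylbut-2-en-1-ol (prenol) | CC(C)=CCO | starting material
3 | 3-methylbut-2-en-1-yl 4-methylcyclohex-3-ene-1-carboxylate (racemic) | CC1=CCC(CC1)C(=O)OCC=C(C)C | intermediate
4 | trimethyl{[(3-methylbut-2-en-1-yl)oxy](4-methylcyclohex-3-en-1-ylidene)methoxy}silane (silyl ketene acetal, E/Z mixture) | CC1=CCC(CC1)=C(O[Si](C)(C)C)OCC=C(C)C | intermediate
5 | trimethylsilyl 4-methyl-1-(2-methylbut-3-en-2-yl)cyclohex-3-ene-1-carboxylate (racemic) | C=CC(C)(C)C1(CCC(C)=CC1)C(=O)O[Si](C)(C)C | intermediate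
6 | rac-4-methyl-1-(2-methylbut-3-en-2-yl)cyclohex-3-ene-1-carboxylic acid | C=CC(C)(C)C1(CCC(C)=CC1)C(O)=O | intermediate
7 | 1-phenylethan-1-amine (one enantiomer; the structures of 7 and 8 do not show the hand of the amine) | CC(N)c1ccccc1 | starting material
8 | 1-phenylethylammonium (R)-4-methyl-1-(2-methylbut-3-en-2-yl)cyclohex-3-ene-1-carboxylate | CC([NH3+])c1ccccc1.[O-]C(=O)[C@]1(C(C)(C)C=C)CCC(C)=CC1 | intermediate
9 | (R)-4-methyl-1-(2-methylbut-3-en-2-yl)cyclohex-3-ene-1-carboxylic acid | OC(=O)[C@]1(C(C)(C)C=C)CCC(C)=CC1 | intermediate
10 | (1S,4R,6S)-6-bromo-1-methyl-4-(2-methylbut-3-en-2-yl)-2-oxabicyclo[2.2.2]octan-3-one | O=C2[C@]1(C(C)(C)C=C)CC[C@](C)(O2)[C@@H](Br)C1 | intermediate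
11 | (1R,3S,4S)-3-bromo-4-chloro-4-methyl-1-(2-methylbut-3-en-2-yl)cyclohexane-1-carbonyl chloride | ClC(=O)[C@]1(C(C)(C)C=C)CC[C@](C)(Cl)[C@@H](Br)C1 | intermediate
12 | (trimethylsilyl)diazomethane | C[Si](C)(C)C=[N+]=[N-] | starting material
13 | 2-diazo-1-[(1R,3S,4S)-3-bromo-4-chloro-4-methyl-1-(2-methylbut-3-en-2-yl)cyclohexyl]ethan-1-one | [N-]=[N+]=CC(=O)[C@]1(C(C)(C)C=C)CC[C@](C)(Cl)[C@@H](Br)C1 | intermediate
14 | 2-bromo-1-[(1R,3S,4S)-3-bromo-4-chloro-4-methyl-1-(2-methylbut-3-en-2-yl)cyclohexyl]ethan-1-one (key-step precursor) | BrCC(=O)[C@]1(C(C)(C)C=C)CC[C@](C)(Cl)[C@@H](Br)C1 | intermediate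
15 | (4R,6R,8S,9S)-4,8-dibromo-9-chloro-5,5,9-trimethylspiro[5.5]undecan-1-one (key-step product) | O=C1CC[C@@H](Br)C(C)(C)[C@]12CC[C@](C)(Cl)[C@@H](Br)C2 | intermediate
16 | (2R,6S,8S,9S)-2,8-dibromo-9-chloro-1,1,9-trimethyl-5-methylidenespiro[5.5]undecane | C=C1CC[C@@H](Br)C(C)(C)[C@]12CC[C@](C)(Cl)[C@@H](Br)C2 | target

Total step count: 8
Longest linear sequence: 8 steps (1 to 16)

**Steps most likely to fail**

Step 7. The bromine transfer may show no facial discrimination: the ligated CuBr2 may not tell the two C5 faces apart, or bromine may be passed on by 14 in a radical chain. The bis(oxazoline) copper system may also turn over slowly. Fallback (known chemistry): ligand control is given up in favour of an unselective but established cyclisation followed by separation of diastereomers. From 14 the cyclisation is run with CuBr and tris(2-pyridylmethyl)amine in 1,2-dichloroethane at 25–40 °C, the usual achiral catalyst system for atom-transfer cyclisation of α-halo carbonyl compounds. This accepts that 15 forms together with its C5 epimer (4S,6R,8S,9S)-4,8-dibromo-9-chloro-5,5,9-trimethylspiro[5.5]undecan-1-one F1. The two diastereomers are separated by chromatography or crystallisation, their configurations are established by X-ray analysis, and the route is rejoined at 15.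

Step 5. Chloride may open the bromonium ion at C11 instead of C10 (bromine migration), the C10 cation may lose a proton, or the acid chloride may acylate the vinyl group under ZnCl2 at 50 °C. Fallback: from 10 the two events are separated. Anhydrous HCl with catalytic ZnCl2 in CH2Cl2 at 0 °C opens the strained lactone to the free chloro acid (1R,3S,4S)-3-bromo-4-chloro-4-methyl-1-(2-methylbut-3-en-2-yl)cyclohexane-1-carboxylic acid F2. Oxalyl chloride with catalytic DMF in CH2Cl2 at 0 °C to rt then gives the acid chloride without Lewis acid or heat, and the route is rejoined at 11.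

Step 8. The C2 carbonyl group is shielded by the spiro carbon and the neighbouring quaternary C6, so cycloaddition of Cp2Ti=CH2 may be slow and prolonged heating may cost HBr or HCl. Fallback: from 15 a Peterson olefination in two stages. Me3SiCH2MgCl/CeCl3 in THF at −78 to 0 °C adds to the ketone as a weakly basic organocerium reagent and gives the β-hydroxysilane (4R,6R,8S,9S)-4,8-dibromo-9-chloro-5,5,9-trimethyl-1-[(trimethylsilyl)methyl]spiro[5.5]undecan-1-ol F3 (either C1 epimer). Aqueous HF in MeCN at rt then brings about the elimination to the exocyclic alkene, and the route is rejoined at 16.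

**Further compounds**

F1 | step 7 | (4S,6R,8S,9S)-4,8-dibromo-9-chloro-5,5,9-trimethylspiro[5.5]undecan-1-one | O=C1CC[C@H](Br)C(C)(C)[C@]12CC[C@](C)(Cl)[C@@H](Br)C2
F2 | step 5 | (1R,3S,4S)-3-bromo-4-chloro-4-methyl-1-(2-methylbut-3-en-2-yl)cyclohexane-1-carboxylic acid | OC(=O)[C@]1(C(C)(C)C=C)CC[C@](C)(Cl)[C@@H](Br)C1
F3 | step 8 | (4R,6R,8S,9S)-4,8-dibromo-9-chloro-5,5,9-trimethyl-1-[(trimethylsilyl)methyl]spiro[5.5]undecan-1-ol (C1 epimers) | C[Si](C)(C)CC1(O)CC[C@@H](Br)C(C)(C)[C@]12CC[C@](C)(Cl)[C@@H](Br)C2
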